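(The data were computed with constants of no real substance.)

Monomer in chains is what you weigh, but every chain must first be begun, so balance the reagent charged in the smaller amount: initiator, 0.50 mM against 0.10 M of free monomer.

| flask | free monomer | initiator | remark | time |
|---|---|---|---|---|
| zeta | 0.050 M (fed, over 12 min) | 0.50 mM | run made earlier; the fed solution adds 0.25 times the starting volume |  |
| beta | 0.075 M (fed, over 12 min) | 0.50 mM | run made earlier; the fed solution adds 0.25 times the starting volume |  |
| flask | 0.10 M (fed, over 12 min) | 0.50 mM | the fed solution adds 0.25 times the starting volume | 12 min |

- zeta (time / min: monomer in chains / %, free monomer / %): 0.500: 1.7, 3.7; 1.33: 0.1, 11.9; 2.50: 0, 22.2; 4.00: 0, 32.7; 6.00: 0.2, 51.6; 8.00: 2.2, 66.1; 10.0: 2.4, 80.7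
- beta (time / min: monomer in chains / %, free monomer / %): 0.833: 0, 7.6; 1.33: 0, 10.2; 2.00: 0.2, 17.9; 2.50: 1.6, 20.9; 4.00: 0.4, 31.6; 6.00: 0.5, 50.0; 10.0: 3.7, 78.8

(readings scatter by 1 percentage point)

- charges are per starting volume, the dose included; the dosed solution carries all of it
- the average divides the monomer in chains by the number of chains begun, living and dead together
- the numbers in the tables scatter by 1 percentage point (one standard deviation)
- candidate steps: free monomer + initiator -> living end + monomer in chains; free monomer + living end -> monomer in chains + living end; initiator -> spent initiator; free monomer -> decomposition product
- the earlier runs do not show the number of chains; that part of a forecast is a guess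
- percentages count the whole charge, also what has not yet gone in

1. average number of monomer units in a chain (chains begun, living or dead) at 12 min
2. part of the free monomer that has reacted at 12 min

In the candidate steps, one initiator begins one chain, so [initiator] charged caps the chains begun; it is the limiting reagent of the chain count. Your tool is the charge ratio, free monomer charged per initiator charged, here 200. Multiply it by the part of the free monomer charged that stands as monomer in chains and you have a floor under the average chain.

How much reacts? At 10.0 min, the beta and zeta readings of monomer in chains, each with a scatter of 1 percentage point, stand in the ratio 1.54, and their charges in 1.50. So I scale the beta reading with the charge and estimate 4.93% in chains for the flask at that time, which makes an estimated floor of 9.87 there. My reckoning stops at a floor, since the earlier runs do not show the chain count.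

The forecast gives 10% reacted and a chain of 50: “The initiator is probably only partly used, so dp is perhaps 50, but this is a guess.”

The flask gives 7.71% reacted and a chain of 107. At 12.0 min it holds 22% of its initiator unbound, against 92% of its free monomer. With 7.60% of its free monomer in chains, the charge ratio now puts the flask's floor at 15.2, so chains begun are 14.2% of the initiator charge.

    free monomer + initiator → living end + monomer in chains (k = 0.670 L mol⁻¹ min⁻¹)
    free monomer + living end → monomer in chains + living end, rate k2*[living end]*[free monomer] (k = 350 L mol⁻¹ min⁻¹)
    initiator → spent initiator (k = 0.0970 min⁻¹)
    free monomer → decomposition product (k = 1.90 × 10⁻⁴ min⁻¹)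

Now charge 2.0 × 10⁻⁴ M of initiator: the ratio becomes 500. If the part in chains falls in step, to 3.04%, the floor stays 15.2, and if the same share of the initiator charge begins chains, the chain comes to 107. That neighbour computes to 109 at 3.27% reacted.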